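I had no constants for these flasks, so I set out to read from the runs the one the decision hangs on: whether Q is still working in the grey flask at 10 h.

| flask | E | Q | remark | time |
|---|---|---|---|---|
| grey | 0.40 M | 1.2 M | the very flask that is asked about, followed so far |  |
| violet | 0.20 M | 1.2 M | run made earlier |  |
| flask | 0.40 M | 1.20 M |  | 10 h |

| run | time / h | J / % |
|---|---|---|
| grey | 0.833 | 48 |
| grey | 2.00 | 50 |
| grey | 4.00 | 48 |
| grey | 10.0 | 50 |
| violet | 0.250 | 59 |
| violet | 0.667 | 39 |
| violet | 1.50 | 35 |
| violet | 4.00 | 33 |

(standard deviation of a reading: 1.5 percentage points)

- elm: at 10 h take out 90% of the J then present, then wait 3.0 h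
- birch: change nothing and wait 3.0 h more
- alder: at 10 h add Q, 50.0% of the amount charged, then wait 3.0 h
- cedar: at 10 h add E, 50.0% of the amount charged, then wait 3.0 h

- J, in percent of the E first charged, at 10 h
- what to do for the largest gain in J; "none" if nothing gains more than 2 percentage points (elm / birch / alder / cedar / none)
- J present, with what was taken out counted in, in percent of the E first charged, after elm
- J present, with what was taken out counted in, in percent of the E first charged, after cedar

- removed J is counted in
- the numbers in the tables scatter by 1.5 percentage points (one standard deviation)
- additions bring no volume worth counting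

Grey J stands flat, so the choice turns on what stopped it. In the violet run J fell at a loss rate, the logarithm of the ratio of two neighbouring readings over the time between them, of 0.993 h⁻¹ at first and then 0.130 h⁻¹. I took this fall as pseudo-first-order in J, with a loss rate proportional to cQ, so the drop in that rate tracks cQ itself. I call the reagent clock the time in which the loss rate of J halves; between the midpoints of those two intervals it read 0.213 h, a rough reading that carries the scatter.

Grey was charged with the same 1.2 M of Q, so I carried the clock over, and 10 h holds 46.9 clock times. I therefore took cQ in grey at 10 h as too small to count and the flask as stalled, not balanced. My reckoning was J at 49.0%, unchanged after elm and cedar, and "none" as the best option. Alder's fresh Q had 3.0 h to act, longer than the clock, so I expected it to cost J.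

The forecast read it otherwise, “both flasks look equilibrated, not stalled”, and gave 49%, cedar as best, 70% after elm and 88% after cedar.

The flask gave 48.4%, none as best, 48.4% after elm, 48.4% after cedar, and alder changed J by −24 percentage points.

    E + Q → J (k = 0.850 L mol⁻¹ min⁻¹)
    Q + L ⇌ D (K = 0.360 L mol⁻¹, k = 1.50 L mol⁻¹ min⁻¹)
    Q → Z (k = 0.0480 min⁻¹)
    Q + J → L (k = 0.0650 L mol⁻¹ min⁻¹)

In the grey flask E + Q to J ran first, half its turnover done in 0.770 min, while Q + J to L and Q to Z ran as long as Q lasted, the latter with 99.9% of its turnover behind it at 2.00 h. Free Q stood at 1.63% of its charge at 1.00 h and at 0% at 10.0 h, 46.9 clocks of 0.213 h after the start, with J 48.4% and L 51.5%. A neighbouring flask charged with 2.0 M of Q, its unbound E also down to 0% at the end, stood at the same 46.9 clocks at 10.0 h and held Q at 0%, with J at 19.2%.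

All runs were computed for an exercise.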